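**Plan**
- **Hardest feature:** the adjacent fully substituted pair C1'(OH)/C6'(CH3)(CH2O-acyl), with the oxygenated methyl C9' trans to the C1' hydroxyl. It sits in a ring whose free 9'-alcohol would add to the C2'=C3'–C4'=O enone.
- **Cuts:** the ester bond C9'O–C(=O) (HMG half ester); the ring–chain bond C1'–C5 (sp2–sp2 coupling); C1'–O (from a C1'–C2' epoxide opened by the C4' ketone); and C9'–O (from a C–H bond of a geminal methyl).
- **Forward order:** the carbocycle is bought as (4R,6R)-actinol. Step 1 closes a temporary C4'–O–C9' bridge (6-oxabicyclo[3.2.1]octane). The bridge is oxidised to the lactone, carried as the lactol through triflation and coupling, used to steer the epoxidation, then cut by reduction. Esterification, C4' oxidation with epoxide opening, and deprotection finish the route.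
- **Stereochemistry:** the bought C4' carbinol sets C6' by 1,5-H transfer. The bridge then sets C1' by exo epoxidation, and C4' is erased as the ketone. The HMG centre comes from esterase desymmetrisation, 2Z from anti hydroiodination, and 4E from (E)-distannylethene.
- **Enabling feature:** C4' (the future carbonyl carbon) and C6' are 1,3-related on the cyclohexane ring. An axial oxygen on C4' is therefore syn-axial to only one geminal methyl, through the six-atom array O–C4'–C5'–C6'–C9'–H.

Key step: step 1

Remark on locants: abscisic acid numbering is used (ring C1' carbinol, C2' methyl-bearing alkene carbon, C4' carbonyl, C6' quaternary, C8' = CH3 on C6', C9' = CH2O on C6', chain C1–C5). The β face carries the chain and C9' in the target; the α face carries C1'–OH and C8'.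
Assumption: the SMILES is read as (1'R,6'S,3''R), i.e. C9' trans to C1'–OH, and the route is built for that isomer.
Assumption: (4R,6R)-actinol, the industrial zeaxanthin intermediate, is taken as a catalogue compound.

Step 1
Reactants: 1 (4R,6R)-4-hydroxy-2,2,6-trimethylcyclohexanone (actinol)
Product: 3 (1S,3R,5R)-1,3-dimethyl-6-oxabicyclo[3.2.1]octan-2-one (C4'–O–C9' bridged ether), via 9'-iodoactinol 2 (not isolated)
Conditions: PhI(OAc)2 (1.6 equiv), I2 (1 equiv), cyclohexane–CH2Cl2, tungsten lamp, 25–30 °C
Reagents that add atoms: none
Why: Acetyl hypoiodite turns the C4' hydroxyl into a hypoiodite whose photolysis gives the C4' alkoxyl radical; this takes H from a C6' methyl through the six-membered O–C4'–C5'–C6'–C9'–H array (1,5-HAT), the primary C9' radical is iodinated to 2, and the C4' oxygen displaces iodide. The closest known reaction type is the hypoiodite reaction by which a 1,3-diaxial hydroxyl functionalises an angular methyl in steroids (6β-OH to C19), the same syn-axial OH/CH3 pair on a cyclohexane chair. The tetrahydrofuran ring closes in the 5-exo-tet mode and creates the 6-oxabicyclo[3.2.1]octane. The new quaternary stereocentre C6' is controlled only by C4': in the chair with the C2' methyl equatorial the (4'R)-oxygen is axial on the β face and reaches only the axial β methyl, so the two diastereotopic methyls are told apart and C9' is the one oxidised. The step needs HAT to beat β-scission and other C–H abstractions; β-scission would give unstabilised primary radicals, the C2' methyl is equatorial on the α face and out of reach, and no other hydrogen sits in a six-membered array.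

Step 2
Reactants: 3 bridged ether ketone
Product: 4 (1R,3R,5R)-1,3-dimethyl-6-oxabicyclo[3.2.1]octane-2,7-dione (keto lactone)
Conditions: RuCl3·xH2O (5 mol %), NaIO4 (4 equiv), EtOAc–MeCN–H2O, rt
Reagents that add atoms: sodium periodate [Na+].[O-]I(=O)(=O)=O
Why: Ruthenium tetroxide oxidation of a cyclic ether to a lactone should attack only the O–CH2 group C9', because the other α-position (C4'–H) is a bridgehead that cannot flatten towards an oxocarbenium-like transition state, and it brings in the second oxygen so that C4' and C9' each keep one when the bridge is cut.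

Step 3
Reactants: 4 keto lactone
Product: 5 (1R,5R)-1,3-dimethyl-7-oxo-6-oxabicyclo[3.2.1]oct-2-en-2-yl trifluoromethanesulfonate
Conditions: KHMDS (1.1 equiv), THF, −78 °C; PhNTf2, −78 to 0 °C; aq. NH4Cl
Reagents that add atoms: N-phenylbis(trifluoromethanesulfonimide) O=S(=O)(N(c1ccccc1)S(=O)(=O)C(F)(F)F)C(F)(F)F
Why: Enolate O-sulfonylation: the ketone can enolise only towards C2' (C6' is quaternary and the lactone has no α-hydrogen), so the tetrasubstituted enol triflate should form regiospecifically as it does from 2,2,6-trimethylcyclohexanone, and the now useless C2' stereocentre is erased.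

Step 4
Reactants: 5 enol triflate lactone
Product: 6 (1R,5R,7ξ)-7-hydroxy-1,3-dimethyl-6-oxabicyclo[3.2.1]oct-2-en-2-yl trifluoromethanesulfonate (bridged lactol as anomer mixture)
Conditions: DIBAL-H (1.1 equiv), CH2Cl2, −78 °C; Rochelle salt work-up
Reagents that add atoms: none
Why: Partial DIBAL-H reduction of a γ-lactone stops at the aluminium hemiacetal at −78 °C and spares the enol triflate; it is placed here so that only borohydride is needed once the dienoate is attached, while the two-atom bridge stays closed (the new C9' centre is an inconsequential anomeric mixture).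

Step 5
Reactants: 7 but-2-ynoic acid
Product: 8 (Z)-3-iodobut-2-enoic acid
Conditions: NaI (1.6 equiv), AcOH, 110 °C
Reagents that add atoms: sodium iodide [Na+].[I-]
Why: Hydroiodination of an ynoic acid with NaI in hot acetic acid is an anti addition (iodide at C3, proton at C2) and should give the (Z)-β-iodo acid, which fixes the 2Z geometry of the target.

Step 6
Reactants: 8 (Z)-3-iodobut-2-enoic acid; 9 2-(trimethylsilyl)ethanol
Product: 10 2-(trimethylsilyl)ethyl (Z)-3-iodobut-2-enoate
Conditions: PPh3, DIAD, THF, 0 °C to rt
Reagents that add atoms: none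
Why: Mitsunobu esterification activates the primary alcohol and not the acid, so the neutral conditions should leave the (Z)-β-iodoacrylate geometry untouched, which nucleophilic acyl-transfer catalysts might not.

Step 7
Reactants: 10 (Z)-iodo ester; 11 (E)-1,2-bis(tributylstannyl)ethene (2.5 equiv)
Product: 12 2-(trimethylsilyl)ethyl (2Z,4E)-3-methyl-5-(tributylstannyl)penta-2,4-dienoate
Conditions: PdCl2(MeCN)2 (5 mol %), DMF, rt
Reagents that add atoms: none
Why: Stille coupling proceeds with retention at both sp2 carbons, the excess of distannane should limit reaction to one tin terminus, and the (E)-ethene unit delivers the 4E geometry.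

Step 8
Reactants: 6 lactol triflate; 12 dienylstannane
Product: 13 2-(trimethylsilyl)ethyl (2Z,4E)-5-[(1R,5R,7ξ)-7-hydroxy-1,3-dimethyl-6-oxabicyclo[3.2.1]oct-2-en-2-yl]-3-methylpenta-2,4-dienoate
Conditions: Pd(PPh3)4 (10 mol %), CuCl (5 equiv), LiCl (6 equiv), degassed DMSO, 60 °C
Reagents that add atoms: none
Why: Copper(I)-accelerated Stille coupling of a hindered cyclohexenyl triflate, the reaction type used with 2,6,6-trimethylcyclohexenyl triflate in retinoid work, should join C1' to C5 with retention of 2Z,4E under base-free conditions that spare the lactol and the silylethyl ester.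

Step 9
Reactants: 13 bridged trienoate
Product: 14 1',2'-α-epoxide of 13 (epoxide oxygen on the face of the one-atom bridge C5' and opposite to the C9'–O bridge)
Conditions: mCPBA (1.05 equiv), NaHCO3, CH2Cl2, −10 °C
Reagents that add atoms: 3-chloroperbenzoic acid O=C(OO)c1cccc(Cl)c1
Why: Prilezhaev epoxidation picks the only electron-rich alkene (tetrasubstituted C1'=C2', as in β-ionylideneacetates, the dienoate being deactivated) and should approach from the exo α face beside the one-atom bridge C5' because the two-atom C9'–O bridge hangs over the β face, which sets C1'–O (and C2'–O) trans to C9'.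

Step 10
Reactants: 14 epoxy lactol
Product: 15 2-(trimethylsilyl)ethyl (2Z,4E)-5-[(1S,2S,4S,6R)-4-hydroxy-2-(hydroxymethyl)-2,6-dimethyl-7-oxabicyclo[4.1.0]heptan-1-yl]-3-methylpenta-2,4-dienoate
Conditions: NaBH4, THF–MeOH, 0 °C
Reagents that add atoms: none
Why: Sodium borohydride reduces the lactol through its open hydroxy aldehyde form and so cuts the temporary bridge to the 4',9'-diol, while the conjugated ester and the tetrasubstituted epoxide are inert to it and no stereocentre changes.

Step 11
Reactants: 16 dimethyl 3-hydroxy-3-methylpentanedioate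
Product: 17 (S)-3-hydroxy-5-methoxy-3-methyl-5-oxopentanoic acid
Conditions: pig liver esterase, phosphate buffer pH 7, 25 °C, 1 M NaOH (pH-stat); then HCl to pH 2
Reagents that add atoms: water O
Why: Enzymatic desymmetrisation: pig liver esterase hydrolyses one ester group of this prochiral diester, a textbook substrate, to the (S)-half ester, whose free carboxyl arm is the one to be bound to C9'–O, so that the centre becomes R in the target.

Step 12
Reactants: 17 (S)-half ester
Product: 19 (S)-5-methoxy-3-methyl-5-oxo-3-(triethylsilyloxy)pentanoic acid, via bis(triethylsilyl) derivative 18 (not isolated)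
Conditions: TESOTf (2.2 equiv), 2,6-lutidine (3 equiv), CH2Cl2, 0 °C; then pH 4 aqueous buffer–THF
Reagents that add atoms: triethylsilyl trifluoromethanesulfonate CC[Si](CC)(CC)OS(=O)(=O)C(F)(F)F
Why: Silyl triflate silylation caps the tertiary hydroxyl (and transiently the acid) so that carboxyl activation cannot lead to β-lactone formation or dehydration, and the labile silyl ester is hydrolysed on work-up without touching the stereocentre.

Step 13
Reactants: 15 epoxy diol; 19 protected (S)-half ester (1.0 equiv)
Product: 20 9'-O-[(3R)-5-methoxy-3-methyl-5-oxo-3-(triethylsilyloxy)pentanoyl] derivative of 15 (4'-hydroxyl free)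
Conditions: DCC (1.1 equiv), DMAP (0.1 equiv), CH2Cl2, −20 to 0 °C
Reagents that add atoms: none
Why: Steglich esterification with one equivalent of a β-branched acyl donor at low temperature should favour the primary 9'-hydroxyl over the secondary 4'-hydroxyl, and it is done while C4' is still a carbinol so that a free 9'-alcohol never meets the enone.

Step 14
Reactants: 20 epoxy alcohol ester
Product: 22 2-(trimethylsilyl)ethyl ester and 3''-O-triethylsilyl ether of the target, via keto epoxide 21 (not isolated)
Conditions: Dess–Martin periodinane (1.5 equiv), NaHCO3, CH2Cl2, 0 °C to rt; aqueous work-up; crude in CH2Cl2, DBU (0.2 equiv), 0 °C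
Reagents that add atoms: none
Why: Dess–Martin oxidation gives the β,γ-epoxy ketone 21, which on catalytic base enolises towards C3' and breaks the C2'–O bond by E1cB (the biomimetic xanthoxin-type isomerisation), leaving the oxygen on C1' with unchanged configuration, creating the C2'=C3'–C4'=O enone and erasing the relay centre C4'.

Step 15
Reactants: 22 doubly silyl-protected target
Product: 23 (2Z,4E)-5-[(1R,6S)-1-hydroxy-6-({[(3R)-3-hydroxy-5-methoxy-3-methyl-5-oxopentanoyl]oxy}methyl)-2,6-dimethyl-4-oxocyclohex-2-en-1-yl]-3-methylpenta-2,4-dienoic acid (target)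
Conditions: TBAF (5 equiv), AcOH (5 equiv), THF, 0 °C to rt
Reagents that add atoms: none
Why: Buffered fluoride triggers the β-silyl fragmentation of the 2-(trimethylsilyl)ethyl ester and cleaves the tertiary triethylsilyl ether in one operation, and the acetic acid buffer suppresses alkoxide formation so that methyl ester, 9'-ester, enone and tertiary allylic alcohol should survive.

**Compound list**
1 | (4R,6R)-4-hydroxy-2,2,6-trimethylcyclohexanone (actinol) | O=C1[C@H](C)C[C@@H](O)CC1(C)C | starting material
2 | (2R,4R,6R)-4-hydroxy-2-(iodomethyl)-2,6-dimethylcyclohexanone | O=C1[C@H](C)C[C@@H](O)C[C@@]1(C)CI | intermediate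
3 | (1S,3R,5R)-1,3-dimethyl-6-oxabicyclo[3.2.1]octan-2-one | O=C1[C@H](C)C[C@@H]2C[C@@]1(C)CO2 | intermediate
4 | (1R,3R,5R)-1,3-dimethyl-6-oxabicyclo[3.2.1]octane-2,7-dione | O=C1[C@H](C)C[C@@H]2C[C@@]1(C)C(=O)O2 | intermediate
5 | (1R,5R)-1,3-dimethyl-7-oxo-6-oxabicyclo[3.2.1]oct-2-en-2-yl triflate | CC1=C(OS(=O)(=O)C(F)(F)F)[C@@]2(C)C[C@@H](C1)OC2=O | intermediate
6 | (1R,5R,7ξ)-7-hydroxy-1,3-dimethyl-6-oxabicyclo[3.2.1]oct-2-en-2-yl triflate (anomers) | CC1=C(OS(=O)(=O)C(F)(F)F)[C@@]2(C)C[C@@H](C1)OC2O | intermediate
7 | but-2-ynoic acid | CC#CC(=O)O | starting material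
8 | (Z)-3-iodobut-2-enoic acid | I/C(C)=C\C(=O)O | intermediate
9 | 2-(trimethylsilyl)ethanol | OCC[Si](C)(C)C | starting material
10 | 2-(trimethylsilyl)ethyl (Z)-3-iodobut-2-enoate | I/C(C)=C\C(=O)OCC[Si](C)(C)C | intermediate
11 | (E)-1,2-bis(tributylstannyl)ethene | CCCC[Sn](CCCC)(CCCC)/C=C/[Sn](CCCC)(CCCC)CCCC | starting material
12 | 2-(trimethylsilyl)ethyl (2Z,4E)-3-methyl-5-(tributylstannyl)penta-2,4-dienoate | CCCC[Sn](CCCC)(CCCC)/C=C/C(C)=C\C(=O)OCC[Si](C)(C)C | intermediate
13 | lactol-bridged trienoate | CC1=C(/C=C/C(C)=C\C(=O)OCC[Si](C)(C)C)[C@@]2(C)C[C@@H](C1)OC2O | intermediate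
14 | lactol-bridged 1',2'-α-epoxide | C[C@]12O[C@@]1(/C=C/C(C)=C\C(=O)OCC[Si](C)(C)C)[C@@]1(C)C[C@@H](C2)OC1O | intermediate
15 | (1'S,2'R,4'S,6'S)-epoxy 4',9'-diol | C[C@]12O[C@@]1(/C=C/C(C)=C\C(=O)OCC[Si](C)(C)C)[C@](C)(CO)C[C@H](O)C2 | intermediate
16 | dimethyl 3-hydroxy-3-methylpentanedioate | COC(=O)CC(C)(O)CC(=O)OC | starting material
17 | (S)-3-hydroxy-5-methoxy-3-methyl-5-oxopentanoic acid | COC(=O)C[C@@](C)(O)CC(=O)O | intermediate
18 | triethylsilyl ester of 19 | COC(=O)C[C@@](C)(O[Si](CC)(CC)CC)CC(=O)O[Si](CC)(CC)CC | intermediate
19 | (S)-5-methoxy-3-methyl-5-oxo-3-(triethylsilyloxy)pentanoic acid | COC(=O)C[C@@](C)(O[Si](CC)(CC)CC)CC(=O)O | intermediate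
20 | 9'-O-acylated epoxy 4'-alcohol | C[C@]12O[C@@]1(/C=C/C(C)=C\C(=O)OCC[Si](C)(C)C)[C@](C)(COC(=O)C[C@](C)(O[Si](CC)(CC)CC)CC(=O)OC)C[C@H](O)C2 | intermediate
21 | 9'-O-acylated 4'-keto 1',2'-epoxide | C[C@]12O[C@@]1(/C=C/C(C)=C\C(=O)OCC[Si](C)(C)C)[C@](C)(COC(=O)C[C@](C)(O[Si](CC)(CC)CC)CC(=O)OC)CC(=O)C2 | intermediate
22 | silylethyl ester and triethylsilyl ether of the target | COC(=O)C[C@@](C)(O[Si](CC)(CC)CC)CC(=O)OC[C@]1(C)CC(=O)C=C(C)[C@]1(O)/C=C/C(C)=C\C(=O)OCC[Si](C)(C)C | intermediate
23 | CNP0274837.1 | COC(=O)C[C@@](C)(O)CC(=O)OC[C@]1(C)CC(=O)C=C(C)[C@]1(O)/C=C/C(C)=C\C(=O)O | target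

**Step count**
- Total: 15 steps.
- Longest linear sequence: 10 steps (1–4, 8–10, 13–15) from actinol.

**Steps most likely to fail**

*Step 1.* The alkoxyl radical may fragment by β-scission. Acetyl hypoiodite may iodinate the ketone at its α-position. The neopentyl iodide may also close too slowly.
The fallback sets out from 1 and comes back at 4.
- Nitrosyl chloride in pyridine should give actinol nitrite F1.
- Barton nitrite photolysis moves NO to the same syn-axial methyl by the same 1,5-H shift, but without any ionic ring closure. The nitroso compound tautomerises to the 9'-aldoxime F2.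
- Deoximation with aqueous nitrous acid frees the aldehyde, which closes onto the C4' hydroxyl to the bridged keto lactol F3.
- Oxidation of the lactol (silver carbonate on Celite) gives keto lactone 4, so steps 1 and 2 are both bypassed.

*Step 8.* Transmetalation at a palladium centre flanked by the bridgehead quaternary carbon and the C2' methyl may be too slow. Protodestannylation or homocoupling of the stannane would then take over.
The fallback sets out from 6 and comes back at 13.
- The hindered C1'–C5 bond is made with a rod-shaped alkyne: Sonogashira coupling with trimethylsilylacetylene gives silyl enyne F4.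
- Potassium carbonate in methanol gives terminal enyne F5.
- Palladium-catalysed hydrostannation with Bu3SnH gives the ring-bound (E)-dienylstannane F6.
- An unhindered Stille coupling with iodide 10, with the roles of the two partners reversed, gives 13.

*Step 13.* The neopentyl primary 9'-hydroxyl and the unhindered secondary 4'-hydroxyl may not be told apart well enough. This would give acylation at the wrong site or at both.
The fallback sets out from 15 and comes back at 21.
- Only the secondary carbinol is oxidised first, with bis(tributyltin) oxide and then bromine, a method selective for secondary over primary alcohols.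
- The 4'-keto 9'-alcohol should rest as the bridged hemiketal F7, which exposes neither an enolisable ketone nor a second acylable hydroxyl.
- Steglich acylation with 19 then drains the open form through its only primary hydroxyl to keto epoxide 21.
- Compound 21 is carried on with DBU as in step 14.

**Further compounds**
F1 | step 1 | (1R,5R)-3,3,5-trimethyl-4-oxocyclohexyl nitrite (actinol nitrite) | O=C1[C@H](C)C[C@@H](ON=O)CC1(C)C
F2 | step 1 | 9'-aldoxime of actinol (5-hydroxy-1,3-dimethyl-2-oxocyclohexanecarbaldehyde oxime) | O=C1[C@H](C)C[C@@H](O)C[C@@]1(C)C=NO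
F3 | step 1 | 7-hydroxy-1,3-dimethyl-6-oxabicyclo[3.2.1]octan-2-one (bridged keto lactol) | O=C1[C@H](C)C[C@@H]2C[C@@]1(C)C(O)O2
F4 | step 8 | lactol-bridged C1'-(trimethylsilylethynyl) alkene | CC1=C(C#C[Si](C)(C)C)[C@@]2(C)C[C@@H](C1)OC2O
F5 | step 8 | lactol-bridged C1'-ethynyl alkene | CC1=C(C#C)[C@@]2(C)C[C@@H](C1)OC2O
F6 | step 8 | lactol-bridged C1'-[(E)-2-(tributylstannyl)ethenyl] alkene | CC1=C(/C=C/[Sn](CCCC)(CCCC)CCCC)[C@@]2(C)C[C@@H](C1)OC2O
F7 | step 13 | 4',9'-bridged hemiketal of the 4'-keto 9'-hydroxy 1',2'-epoxide | C[C@]12O[C@@]1(/C=C/C(C)=C\C(=O)OCC[Si](C)(C)C)[C@@]1(C)C[C@@](O)(C2)OC1
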